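The target is (3S,6R)-3-hydroxy-8'-apo-ε-caroten-8'-al (carotenoid numbering). It is cut first at C7=C8 (Julia–Kocienski olefination), which separates the all-E C20 dialdehyde chain from a C10 ring sulfone.
The ring is then cut at C1–C6 and C2–C3. In the cyclohexene C1–C6 the C4=C5 alkene (methyl on C5) is flanked by C3–O and C6–C7 in a cis-1,4 relation and C6 adjoins the quaternary C1; this is the retron of a Diels–Alder adduct of an E,E-1-alkoxydiene C3=C4–C5=C6 with the C1=C2 bond of 3-methylbut-2-enal, whose formyl group on C2 is deleted afterwards.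
Forward: an enynol gives the E,E diene by alkyne hydroboration and copper-mediated etherification, and the single ring is closed by the catalytic asymmetric [4+2] step. Decarbonylation, conversion of C7–O into a tetrazolyl sulfone and exchange of the C3 protecting group follow; the chain is joined last and the silyl ether removed.
Stereochemistry: the cis C3/C6 relation comes from the diene geometry and suprafacial addition, and the absolute configuration from the chiral oxazaborolidine–AlBr3 catalyst (endo adduct purified). The C7=C8 geometry comes from the E-selective olefination and the other chain alkenes from the all-E dialdehyde.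

Key step: step 4

Assumption: atoms carry carotenoid numbers (ring C1–C6 with C1 the gem-dimethyl carbon, chain C7 to C8'); the all-E C20 dialdehyde 14 is taken as purchasable; and the (S)-prolinol-derived catalyst is assigned to the required facial attack from the formyl C–H···O binding model, its mirror image being used unchanged in step 4 if the sense is the opposite.

Step 1
Reactants: 1 (2E)-3-methylpent-2-en-4-yn-1-ol
Product: 2 triisopropyl{[(2E)-3-methylpent-2-en-4-yn-1-yl]oxy}silane
Conditions: TIPSCl, imidazole, DMF, 0 °C → rt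
Reagents that add atoms: chlorotriisopropylsilane, CC(C)[Si](Cl)(C(C)C)C(C)C
Why: Silylation of a primary allylic alcohol with a trialkylsilyl chloride and imidazole is routine and masks the hydroxyl against the borane of step 2 and the Lewis acid of step 4.

Step 2
Reactants: 2 triisopropyl{[(2E)-3-methylpent-2-en-4-yn-1-yl]oxy}silane
Product: 3 4,4,5,5-tetramethyl-2-[(1E,3E)-3-methyl-5-[(triisopropylsilyl)oxy]penta-1,3-dien-1-yl]-1,3,2-dioxaborolane
Conditions: pinacolborane (1.2 equiv), Cp2Zr(H)Cl (5 mol %), Et3N (10 mol %), CH2Cl2, 25–40 °C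
Reagents that add atoms: pinacolborane, CC1(C)OBOC1(C)C
Why: Zirconocene-hydride-catalysed hydroboration of a terminal alkyne adds H–B syn and anti-Markovnikov, so the new C3=C4 bond should be E while the trisubstituted E alkene is left untouched.

Step 3
Reactants: 3 4,4,5,5-tetramethyl-2-[(1E,3E)-3-methyl-5-[(triisopropylsilyl)oxy]penta-1,3-dien-1-yl]-1,3,2-dioxaborolane; 4 4-methoxybenzyl alcohol
Product: 5 triisopropyl{[(2E,4E)-5-[(4-methoxybenzyl)oxy]-3-methylpenta-2,4-dien-1-yl]oxy}silane
Conditions: 4 (10 equiv), Cu(OAc)2 (2 equiv), Et3N (4 equiv), 3-hexyne (additive), CH2Cl2, 4 Å MS, rt; chromatography on Et3N-deactivated silica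
Reagents that add atoms: none
Why: Chan–Lam-type oxidative C–O coupling of an alkenylboronate with an alcohol promoted by divalent copper proceeds with retention of alkene geometry, a known entry to 1-alkoxy-1,3-dienes, and so should deliver the E,E diene without an isomer separation.

Step 4
Reactants: 5 triisopropyl{[(2E,4E)-5-[(4-methoxybenzyl)oxy]-3-methylpenta-2,4-dien-1-yl]oxy}silane; 6 3-methylbut-2-enal
Product: 7 (1S,2R,5S)-2-[(4-methoxybenzyl)oxy]-4,6,6-trimethyl-5-{[(triisopropylsilyl)oxy]methyl}cyclohex-3-ene-1-carbaldehyde (formyl, ether and silyloxymethyl groups all cis)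
Conditions: 6 (4 equiv), (3aS)-3,3-diphenyl-1-(2-methylphenyl)tetrahydro-1H,3H-pyrrolo[1,2-c][1,3,2]oxazaborole (20 mol %) + AlBr3 (16 mol %), CH2Cl2, −78 → −40 °C; chromatographic removal of the minor diastereomer
Reagents that add atoms: none
Why: Proposed new method: the AlBr3-activated oxazaborolidine binds the formyl oxygen of 6, the lowered LUMO has its largest coefficient at the β-carbon, and the diene terminus C6 (remote from oxygen, next to the methyl-bearing C5, largest HOMO coefficient) attacks there while C3 bonds to the α-carbon in a concerted, strongly asynchronous [4+2] cycloaddition; the closest known reaction type is the chiral oxazaborolidinium-catalysed Diels–Alder reaction of α- or β-monosubstituted enals with 1-oxygenated dienes, which has not been extended to a β,β-disubstituted enal. The one ring formed, the cyclohexene C1–C6, closes by intermolecular suprafacial–suprafacial [4+2] addition, so the quaternary C1 arises during ring formation and not by alkylation. C3 and C6 become cis because both termini of the E,E diene carry their substituents outside, C2 is set cis to them by the endo orientation of the coordinated formyl group, and the absolute configuration of all three comes from the catalyst, which covers one face of the bound enal so that the diene adds to the Re face of the α-carbon (C2 becomes S). The step needs regio-, endo- and chemoselectivity: the matched donor effects of the C3 alkoxy and C5 methyl groups fix the orientation, while an alkyl instead of a silyl enol ether, low temperature and excess enal are meant to disfavour Mukaiyama–Michael and hetero-Diels–Alder pathways at the formyl group. Because an exo adduct would end, after loss of the formyl group, as the enantiomer of 8, the minor diastereomer has to be removed at this stage.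

Step 5
Reactants: 7 (1S,2R,5S)-2-[(4-methoxybenzyl)oxy]-4,6,6-trimethyl-5-{[(triisopropylsilyl)oxy]methyl}cyclohex-3-ene-1-carbaldehyde
Product: 8 {[(1R,4S)-4-[(4-methoxybenzyl)oxy]-2,6,6-trimethylcyclohex-2-en-1-yl]methoxy}triisopropylsilane
Conditions: RhCl(PPh3)3 (1.1 equiv), degassed xylene, 130 °C
Reagents that add atoms: none
Why: Tsuji–Wilkinson decarbonylation (oxidative addition of the formyl C–H bond to monovalent rhodium, CO migration to the metal and C–H reductive elimination) should replace CHO by H at C2 and leave C3 and C6 untouched.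

Step 6
Reactants: 8 {[(1R,4S)-4-[(4-methoxybenzyl)oxy]-2,6,6-trimethylcyclohex-2-en-1-yl]methoxy}triisopropylsilane
Product: 9 [(1R,4S)-4-[(4-methoxybenzyl)oxy]-2,6,6-trimethylcyclohex-2-en-1-yl]methanol
Conditions: Bu4NF, THF, 0 °C → rt
Reagents that add atoms: none
Why: Fluoride-mediated desilylation cleaves the Si–O bond of the primary silyl ether and does not affect the benzylic ether at C3.

Step 7
Reactants: 9 [(1R,4S)-4-[(4-methoxybenzyl)oxy]-2,6,6-trimethylcyclohex-2-en-1-yl]methanol
Product: 10 5-({[(1R,4S)-4-[(4-methoxybenzyl)oxy]-2,6,6-trimethylcyclohex-2-en-1-yl]methyl}sulfanyl)-1-phenyl-1H-tetrazole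
Conditions: 1-phenyl-1H-tetrazole-5-thiol, PPh3, DIAD, THF, 0 °C → rt
Reagents that add atoms: 1-phenyl-1H-tetrazole-5-thiol, Sc1nnnn1-c1ccccc1
Why: In this Mitsunobu thioetherification the primary alkoxyphosphonium ion is displaced at C7 by the acidic heteroaryl thiol, and only C7 can react because C3 is still an ether.

Step 8
Reactants: 10 5-({[(1R,4S)-4-[(4-methoxybenzyl)oxy]-2,6,6-trimethylcyclohex-2-en-1-yl]methyl}sulfanyl)-1-phenyl-1H-tetrazole
Product: 11 5-({[(1R,4S)-4-[(4-methoxybenzyl)oxy]-2,6,6-trimethylcyclohex-2-en-1-yl]methyl}sulfonyl)-1-phenyl-1H-tetrazole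
Conditions: (NH4)6Mo7O24·4H2O (10 mol %), 30% aq. H2O2, EtOH, 0 °C → rt
Reagents that add atoms: hydrogen peroxide, OO
Why: Molybdate-catalysed peroxide oxidation of a sulfide to the sulfone is chemoselective in the presence of an unactivated trisubstituted alkene, and the C3 oxygen is kept as its ether so that no hydroxyl-directed epoxidation can occur.

Step 9
Reactants: 11 5-({[(1R,4S)-4-[(4-methoxybenzyl)oxy]-2,6,6-trimethylcyclohex-2-en-1-yl]methyl}sulfonyl)-1-phenyl-1H-tetrazole
Product: 12 (1S,4R)-3,5,5-trimethyl-4-{[(1-phenyl-1H-tetrazol-5-yl)sulfonyl]methyl}cyclohex-2-en-1-ol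
Conditions: DDQ (1.2 equiv), CH2Cl2/pH 7 phosphate buffer (10:1), 0 °C
Reagents that add atoms: none
Why: Oxidative cleavage of the 4-methoxybenzyl ether by DDQ (benzylic hydride abstraction, then hydrolysis of the oxocarbenium ion) frees the C3 hydroxyl before the oxidant-sensitive polyene is present.

Step 10
Reactants: 12 (1S,4R)-3,5,5-trimethyl-4-{[(1-phenyl-1H-tetrazol-5-yl)sulfonyl]methyl}cyclohex-2-en-1-ol
Product: 13 5-({[(1R,4S)-2,6,6-trimethyl-4-[(triethylsilyl)oxy]cyclohex-2-en-1-yl]methyl}sulfonyl)-1-phenyl-1H-tetrazole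
Conditions: TESCl, imidazole, CH2Cl2, 0 °C
Reagents that add atoms: chlorotriethylsilane, CC[Si](Cl)(CC)CC
Why: Silylation of the secondary allylic alcohol gives a base-stable ether that can later be removed under conditions a polyenal tolerates.

Step 11
Reactants: 13 5-({[(1R,4S)-2,6,6-trimethyl-4-[(triethylsilyl)oxy]cyclohex-2-en-1-yl]methyl}sulfonyl)-1-phenyl-1H-tetrazole; 14 (2E,4E,6E,8E,10E,12E,14E)-2,6,11,15-tetramethylhexadeca-2,4,6,8,10,12,14-heptaenedial
Product: 16 (3S,6R)-3-[(triethylsilyl)oxy]-8'-apo-ε-caroten-8'-al, via potassium α-sulfonyl carbanion 15 (not isolated)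
Conditions: KN(SiMe3)2 (1.05 equiv), THF, −78 °C, 30 min; then cannulated into 14 (3 equiv) in THF, −78 → −20 °C; subdued light
Reagents that add atoms: none
Why: In this Julia–Kocienski olefination the metallated 1-phenyltetrazolyl sulfone adds to one formyl group, Smiles rearrangement and loss of SO2 and tetrazolate give the C7=C8 alkene with the E preference typical of this sulfone class, and the excess of dialdehyde suppresses double olefination.

Step 12
Reactants: 16 (3S,6R)-3-[(triethylsilyl)oxy]-8'-apo-ε-caroten-8'-al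
Product: 17 (3S,6R)-3-hydroxy-8'-apo-ε-caroten-8'-al
Conditions: HF·pyridine, excess pyridine, THF, 0 °C → rt, subdued light
Reagents that add atoms: none
Why: Buffered fluoride cleavage of the triethylsilyl ether should liberate the allylic alcohol without acid-induced ionisation at C3 or damage to the polyenal.

Compound list
1 | (2E)-3-methylpent-2-en-4-yn-1-ol | C#C/C(C)=C/CO | starting material
2 | triisopropyl{[(2E)-3-methylpent-2-en-4-yn-1-yl]oxy}silane | C#C/C(C)=C/CO[Si](C(C)C)(C(C)C)C(C)C | intermediate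
3 | 4,4,5,5-tetramethyl-2-[(1E,3E)-3-methyl-5-[(triisopropylsilyl)oxy]penta-1,3-dien-1-yl]-1,3,2-dioxaborolane | CC1(C)OB(/C=C/C(C)=C/CO[Si](C(C)C)(C(C)C)C(C)C)OC1(C)C | intermediate
4 | 4-methoxybenzyl alcohol | COc1ccc(CO)cc1 | starting material
5 | triisopropyl{[(2E,4E)-5-[(4-methoxybenzyl)oxy]-3-methylpenta-2,4-dien-1-yl]oxy}silane | COc1ccc(CO/C=C/C(C)=C/CO[Si](C(C)C)(C(C)C)C(C)C)cc1 | intermediate
6 | 3-methylbut-2-enal | CC(C)=CC=O | starting material
7 | (1S,2R,5S)-2-[(4-methoxybenzyl)oxy]-4,6,6-trimethyl-5-{[(triisopropylsilyl)oxy]methyl}cyclohex-3-ene-1-carbaldehyde, all-cis | CC1=C[C@@H](OCc2ccc(OC)cc2)[C@@H](C=O)C(C)(C)[C@H]1CO[Si](C(C)C)(C(C)C)C(C)C | intermediate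
8 | {[(1R,4S)-4-[(4-methoxybenzyl)oxy]-2,6,6-trimethylcyclohex-2-en-1-yl]methoxy}triisopropylsilane | CC1=C[C@@H](OCc2ccc(OC)cc2)CC(C)(C)[C@H]1CO[Si](C(C)C)(C(C)C)C(C)C | intermediate
9 | [(1R,4S)-4-[(4-methoxybenzyl)oxy]-2,6,6-trimethylcyclohex-2-en-1-yl]methanol | CC1=C[C@@H](OCc2ccc(OC)cc2)CC(C)(C)[C@H]1CO | intermediate
10 | 5-({[(1R,4S)-4-[(4-methoxybenzyl)oxy]-2,6,6-trimethylcyclohex-2-en-1-yl]methyl}sulfanyl)-1-phenyl-1H-tetrazole | CC1=C[C@@H](OCc2ccc(OC)cc2)CC(C)(C)[C@H]1CSc3nnnn3-c4ccccc4 | intermediate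
11 | 5-({[(1R,4S)-4-[(4-methoxybenzyl)oxy]-2,6,6-trimethylcyclohex-2-en-1-yl]methyl}sulfonyl)-1-phenyl-1H-tetrazole | CC1=C[C@@H](OCc2ccc(OC)cc2)CC(C)(C)[C@H]1CS(=O)(=O)c3nnnn3-c4ccccc4 | intermediate
12 | (1S,4R)-3,5,5-trimethyl-4-{[(1-phenyl-1H-tetrazol-5-yl)sulfonyl]methyl}cyclohex-2-en-1-ol | CC1=C[C@@H](O)CC(C)(C)[C@H]1CS(=O)(=O)c2nnnn2-c3ccccc3 | intermediate
13 | 5-({[(1R,4S)-2,6,6-trimethyl-4-[(triethylsilyl)oxy]cyclohex-2-en-1-yl]methyl}sulfonyl)-1-phenyl-1H-tetrazole | CC1=C[C@@H](O[Si](CC)(CC)CC)CC(C)(C)[C@H]1CS(=O)(=O)c2nnnn2-c3ccccc3 | intermediate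
14 | (2E,4E,6E,8E,10E,12E,14E)-2,6,11,15-tetramethylhexadeca-2,4,6,8,10,12,14-heptaenedial (crocetindialdehyde) | O=C/C(C)=C/C=C/C(C)=C/C=C/C=C(C)/C=C/C=C(C)/C=O | starting material
15 | potassium salt of the C7 carbanion of sulfone 13 | [K+].CC1=C[C@@H](O[Si](CC)(CC)CC)CC(C)(C)[C@H]1[CH-]S(=O)(=O)c2nnnn2-c3ccccc3 | intermediate
16 | (3S,6R)-3-[(triethylsilyl)oxy]-8'-apo-ε-caroten-8'-al | CC1=C[C@@H](O[Si](CC)(CC)CC)CC(C)(C)[C@H]1/C=C/C(C)=C/C=C/C(C)=C/C=C/C=C(C)/C=C/C=C(\C)C=O | intermediate
17 | (3S,6R)-3-hydroxy-8'-apo-ε-caroten-8'-al, i.e. (2E,4E,6E,8E,10E,12E,14E,16E)-17-[(1R,4S)-4-hydroxy-2,6,6-trimethylcyclohex-2-en-1-yl]-2,6,11,15-tetramethylheptadeca-2,4,6,8,10,12,14,16-octaenal | CC1=C[C@@H](O)CC(C)(C)[C@H]1/C=C/C(C)=C/C=C/C(C)=C/C=C/C=C(C)/C=C/C=C(\C)C=O | target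

Total step count: 12. Longest linear sequence: 12 steps (1 → 17); compounds 4, 6 and 14 enter as purchased materials.

Steps most likely to fail

1. Step 4 (Proposed new method). The β,β-disubstituted carbon may react too slowly, so that the activated enal is consumed by hetero-Diels–Alder addition across its formyl group or the acid-labile dienol ether decomposes. Incomplete endo selectivity would in addition erode the enantiomeric purity of 8.
Fallback, from 5 and back at 8: diene 5 is combined under the catalyst of step 4 with ethyl (2E)-4-oxobut-2-enoate, an enal with a single β-substituent and so inside the documented scope of oxazaborolidinium catalysis with 1-oxygenated dienes. Formyl coordination should place the ester-bearing carbon at C1 and give ethyl 6-formyl-5-[(4-methoxybenzyl)oxy]-3-methyl-2-{[(triisopropylsilyl)oxy]methyl}cyclohex-3-ene-1-carboxylate (formyl, ether and silyloxymethyl groups cis, ester trans) F1. Tsuji–Wilkinson decarbonylation with RhCl(PPh3)3 then gives ethyl 5-[(4-methoxybenzyl)oxy]-3-methyl-2-{[(triisopropylsilyl)oxy]methyl}cyclohex-3-ene-1-carboxylate F2. LiN(iPr)2 followed by MeI methylates C1 to ethyl 5-[(4-methoxybenzyl)oxy]-1,3-dimethyl-2-{[(triisopropylsilyl)oxy]methyl}cyclohex-3-ene-1-carboxylate F3, of which either C1 epimer serves. LiAlH4 gives {5-[(4-methoxybenzyl)oxy]-1,3-dimethyl-2-{[(triisopropylsilyl)oxy]methyl}cyclohex-3-en-1-yl}methanol F4, MsCl/Et3N gives its methanesulfonate F5, and LiBHEt3 in refluxing THF reduces the neopentyl sulfonate to the second C1 methyl group, which is compound 8.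

2. Step 5. The alkylrhodium hydride may undergo β-hydride or β-alkoxide elimination instead of reductive elimination, or the β-alkoxy aldehyde may lose 4-methoxybenzyl alcohol thermally to a conjugated dienal at the temperature that the hindered formyl group requires.
Fallback, from 7 and back at 8: Pinnick oxidation (NaClO2, NaH2PO4, 2-methylbut-2-ene, t-BuOH/H2O) converts 7 into (1S,2R,5S)-2-[(4-methoxybenzyl)oxy]-4,6,6-trimethyl-5-{[(triisopropylsilyl)oxy]methyl}cyclohex-3-ene-1-carboxylic acid F6. Coupling with 1-hydroxypyridine-2(1H)-thione (DCC, CH2Cl2, dark) gives the 2-thioxopyridin-1(2H)-yl ester of this acid F7. Visible-light Barton decarboxylation in the presence of t-BuSH at room temperature then reduces the C2 radical to CH2 and gives 8.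

3. Step 11. The symmetrical dialdehyde may be olefinated twice, its low solubility at −78 °C may starve the carbanion of electrophile and let the sulfone self-condense, and E selectivity at C7=C8 may be incomplete with a conjugated aldehyde.
Fallback, from 14 and 13 and back at 16: the statistical event is moved to the cheap component. Dialdehyde 14 with HC(OMe)3 and catalytic pyridinium p-toluenesulfonate in MeOH/CH2Cl2, stopped at partial conversion, gives (2E,4E,6E,8E,10E,12E,14E)-16,16-dimethoxy-2,6,11,15-tetramethylhexadeca-2,4,6,8,10,12,14-heptaenal F8, which is separated from the dialdehyde and the bis-acetal on basified silica. Olefination of F8 with one equivalent of carbanion 15 under the conditions of step 11, now in a more soluble and strictly mono-electrophilic partner, gives the dimethyl acetal of 16 F9. Brief treatment with pyridinium p-toluenesulfonate in wet acetone releases the formyl group and returns 16; a trace of iodine in daylight would equilibrate any 7Z isomer to the all-E polyene.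

Further compounds
F1 | step 4 | ethyl 6-formyl-5-[(4-methoxybenzyl)oxy]-3-methyl-2-{[(triisopropylsilyl)oxy]methyl}cyclohex-3-ene-1-carboxylate (formyl, ether and silyloxymethyl cis, ester trans) | CC1=C[C@@H](OCc2ccc(OC)cc2)[C@@H](C=O)[C@H](C(=O)OCC)[C@H]1CO[Si](C(C)C)(C(C)C)C(C)C
F2 | step 4 | ethyl 5-[(4-methoxybenzyl)oxy]-3-methyl-2-{[(triisopropylsilyl)oxy]methyl}cyclohex-3-ene-1-carboxylate | CC1=C[C@@H](OCc2ccc(OC)cc2)C[C@H](C(=O)OCC)[C@H]1CO[Si](C(C)C)(C(C)C)C(C)C
F3 | step 4 | ethyl 5-[(4-methoxybenzyl)oxy]-1,3-dimethyl-2-{[(triisopropylsilyl)oxy]methyl}cyclohex-3-ene-1-carboxylate (C1 epimers) | CC1=C[C@@H](OCc2ccc(OC)cc2)CC(C)(C(=O)OCC)[C@H]1CO[Si](C(C)C)(C(C)C)C(C)C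
F4 | step 4 | {5-[(4-methoxybenzyl)oxy]-1,3-dimethyl-2-{[(triisopropylsilyl)oxy]methyl}cyclohex-3-en-1-yl}methanol (C1 epimers) | CC1=C[C@@H](OCc2ccc(OC)cc2)CC(C)(CO)[C@H]1CO[Si](C(C)C)(C(C)C)C(C)C
F5 | step 4 | {5-[(4-methoxybenzyl)oxy]-1,3-dimethyl-2-{[(triisopropylsilyl)oxy]methyl}cyclohex-3-en-1-yl}methyl methanesulfonate (C1 epimers) | CC1=C[C@@H](OCc2ccc(OC)cc2)CC(C)(COS(C)(=O)=O)[C@H]1CO[Si](C(C)C)(C(C)C)C(C)C
F6 | step 5 | (1S,2R,5S)-2-[(4-methoxybenzyl)oxy]-4,6,6-trimethyl-5-{[(triisopropylsilyl)oxy]methyl}cyclohex-3-ene-1-carboxylic acid | CC1=C[C@@H](OCc2ccc(OC)cc2)[C@@H](C(=O)O)C(C)(C)[C@H]1CO[Si](C(C)C)(C(C)C)C(C)C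
F7 | step 5 | 2-thioxopyridin-1(2H)-yl (1S,2R,5S)-2-[(4-methoxybenzyl)oxy]-4,6,6-trimethyl-5-{[(triisopropylsilyl)oxy]methyl}cyclohex-3-ene-1-carboxylate | CC1=C[C@@H](OCc2ccc(OC)cc2)[C@@H](C(=O)ON3C=CC=CC3=S)C(C)(C)[C@H]1CO[Si](C(C)C)(C(C)C)C(C)C
F8 | step 11 | (2E,4E,6E,8E,10E,12E,14E)-16,16-dimethoxy-2,6,11,15-tetramethylhexadeca-2,4,6,8,10,12,14-heptaenal | COC(OC)/C(C)=C/C=C/C(C)=C/C=C/C=C(C)/C=C/C=C(C)/C=O
F9 | step 11 | dimethyl acetal of (3S,6R)-3-[(triethylsilyl)oxy]-8'-apo-ε-caroten-8'-al | CC1=C[C@@H](O[Si](CC)(CC)CC)CC(C)(C)[C@H]1/C=C/C(C)=C/C=C/C(C)=C/C=C/C=C(C)/C=C/C=C(\C)C(OC)OC
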